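Conventions: atoms carry the number of their position in the SMILES string of the target (C1, C2, C3, O4, C5, O6, C7, C8, C9 … C30, O31). Ring A is the δ-lactone (C2, O4, C5, C7, C8, C9), ring B the cyclohexane (C9, C10, C11, C12, C26, C27), ring C the cyclopentane (C12, C22, C23, C25, C26), ring D the carbocycle (C12, C13, C14, C16, C17, C22) that becomes a bicyclo[2.2.2]octane with the bridge C23–C30, and ring E the γ-lactone (C17, C18, O20, C21, C22). The "cage face" of ring B is the face on which C22 leaves C12; the "open face" is the face of H26. Compound numbers are those of the steps and of the compound list.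

## Analysis of the target

The target is hexacyclic: a bicyclo[2.2.2]octanone (bridgeheads C14 and C22) is tied by ring C into an isotwistane, ring B is fused to it at C12–C26, and the lactone rings A (spiro at C9) and E hang on the periphery. It has eight stereocentres, six of them fully substituted (C9, C12, C14, C22, C23, C27); C12–C22–C23 are three contiguous quaternary carbons and C9–C27 is a quaternary carbon next to a tertiary carbinol. On ring B the bonds C12–C22, C26–C25, C27–O29 and C9–C8 lie on the cage face, while C13, H26, C28 and C2 lie on the open face. On the bicycle, H17 looks at the C23–C30 bridge and C18 at the C12–C13 bridge. The sensitive groups are the enoate of ring A (a Michael acceptor), the tertiary alcohol next to the spiro centre, C17 (α to a lactone carbonyl) and C26 (epimerizable whenever C27 is a ketone). The C30 ketone has no α-hydrogen and is flanked by two quaternary carbons. The difficulty lies in the two bonds between fully substituted carbons (C22–C23 and C9–C2) and in the fact that C21 caps the cage face of ring B: every reagent reaches C9 and C27 from the open face, which dictates the order of bond formation there. The strategy rests on ring E: its oxygen-bearing carbon C21 is a one-carbon branch on bridgehead C22, it is γ to the carboxyl carbon C18, and it is the only γ-carbon with hydrogen (C12, C23 and C14 are quaternary). The whole carbon skeleton can therefore be built with a plain methyl group at C22, and O20–C21 is made last on the cage by carboxylate-directed C–H activation.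

## Retrosynthetic reasoning

36 ⇒ 33. The C7=C8 double bond is removed first. This keeps a conjugate acceptor out of the step that makes C27; forward, the δ-lactone enolate of 33 is selenated at C7 and the selenoxide eliminates toward C8.

33 ⇒ 32. The C27–C28 bond is cut to a ketone and a methyl nucleophile. The cage face of C27 is blocked by C21, so the nucleophile must come from the open face, which places C28 there and O29 on the cage face, as required. The C30 ketone is shielded and both lactones are hindered esters, so chemoselectivity can be expected.

32 ⇒ 29. C9–C2 and O4–C5 are cut together: a three-carbon ketone electrophile adds to the C9 enol silane of 29 and the new tertiary alkoxide closes ring A on the pendant ester. The order is forced by the face argument: whatever bonds to C9 last arrives on the open face, and the target has C2 there and C8 on the cage face. Bringing C8 in after the C2 unit, or moving C8 from C27 to C9 by a 1,2-shift after a carbonyl addition, would give the C9 epimer.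

29 ⇒ 27. C8–C9 is cut to the enamine of ketone 27 and an acrylate ester; this uses the only methylene α to C27.

27 ⇒ 26. O20–C21 is cut (key step). This puts the risk in one step on a rigid substrate in which only one C–H site is within reach of the carboxylate, and lets every earlier step carry a robust methyl group instead of an oxygenated carbon at the most crowded position.

26 ⇒ 25 ⇒ 23 ⇒ 22. These are functional-group changes (ester cleavage, oxidation and deketalization) plus the C17–H bond: hydrogenation of the C16=C17 enoate of 22, delivered by the C30 hydroxyl group, sets C17.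

22 ⇒ 20. C22–C23 and C14–C30 are cut in a tethered [4+2]: the ring-D dienoate of 20 and its enol ether. The tether through C25–C26 fixes regiochemistry and face, so C14, C22 and C23 follow from C12 and C26; the bond between the quaternary carbons C22 and C23 is made intramolecularly in a five-membered ring.

20 ⇒ 19 ⇒ 18 ⇒ 17. The enol ether geometry, which decides on which side of C30 the oxygen sits, is derived from an α-methylene aldehyde (19) by 1,4-hydrosilylation; 19 comes from the protected allylic alcohol of 17.

17 ⇒ 16 ⇒ 15 ⇒ 14 ⇒ 13. Ring D is dismantled: C22–C21 by methyl cross-coupling of an enol triflate, C17–C22 by a Dieckmann condensation, and C16–C17 by coupling of a zinc ester enolate with a (Z)-vinyl iodide. The Z geometry holds C13 and C17 cis, as ring closure needs.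

13 ⇒ 9 + 12. C12–C13 is cut to the ester enolate of 9 and the allylic bromide 12 (from 10 through 11). This creates the quaternary C12 under 1,2-control by C26.

9 ⇒ 8 ⇒ 3 + 6. C26–C25 and the C12–H bond are cut: asymmetric conjugate reduction of enone ester 3 and trans-alkylation of the resulting enolate with 6 set C26, the centre from which all others are relayed. 3 comes from 1 through 2, and 6 from 4 through 5.

## Alternatives that were turned down

Alternative 1: The C12–C13 bond is disconnected; forward, a thermal disrotatory 6π-electrocyclization across C13=C14–C16=C17–C22=C12, with the central diene held in a butyrolactone, closes ring D, makes the spiro centre C12 and gives A1. In its favour, ring E and its oxygen are present from the start, so no C–H oxidation is needed, and the quaternary C12 comes from a pericyclic step without reagents; on these points it is stronger than the chosen route. Against it, the C12 terminus is a fully substituted exocyclic alkene, so the reactive conformer suffers allylic strain, high temperatures are needed, and hydrogen shifts compete. The configuration at C12 depends on torquoselectivity steered only by the neighbouring C26, and two exocyclic alkene geometries must be built first. After A1 the bicycle and three quaternary centres are still missing. The chosen route makes C12 by an enolate alkylation with ordinary 1,2-induction and offers a late key step whose site selectivity is fixed by the skeleton.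

Alternative 2: The bonds C23–C25, C14–C16 and C17–C22 are disconnected back to a flat arene; forward, a Claisen shift of a chiral secondary allyl group from the phenolic oxygen to C23 gives an ortho-dienone whose diene C22=C12–C13=C14 is trapped by an acrylate tethered through the C21 oxygen, delivering A2. In step economy it is clearly stronger: three rings and four stereocentres come from one operation, the lactone oxygen is never a problem, and chirality comes from a cheap allylic alcohol. Against it for this target, the tether sits on a diene carbon in the diene plane, so the face of addition relative to the new C23 centre rests only on methyl versus crotyl. The ortho-dienone can also rearrange on to the para position or dimerize, and two ortho carbons compete. Above all, C12 is left as an alkene carbon in A2, so the quaternary C12, ring C and ring B must all be made afterwards on a congested bicycle, and the crotyl group must be cut down. The chosen route has C12, ring B and the ring-C tether in place before the cage forms and lets the tether decide the face.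

Alternative 3: The bonds C12–C22 and C16–C17 are disconnected; forward, an exocyclic diene C12=C13–C14=C16 on ring B adds to a tethered 4-acyl butenolide alkene C17=C22, closing ring D and ring C and giving A3. It is stronger in that the vicinal quaternary pair C12–C22, C17 and ring E arise together with cis fusion, so neither a hydrogenation nor a C–H oxidation is needed. Against it, A3 still lacks the one-carbon bridge C30 and both quaternary centres that flank it: C23 is a ketone carbon that needs a methyl group and C30, and C14 is an alkene carbon that must become quaternary by ring closure on the cage. Those are two further bonds to fully substituted carbons with uncertain regio- and stereocontrol. The chosen route forms both bonds of that bridge (C22–C23 and C14–C30) in one tethered cycloaddition and pays for it with the late lactonization.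

Key step: step 21

Assumption: in step 5 the (S)-ligand is taken to deliver hydride to the face of C12 that gives the (1S) ester, by analogy with 3-alkylcyclohex-2-enones; if the sense is the opposite, the (R)-ligand is used and nothing else changes. Compound 15 is written as its enol.

## Route

Step 1
Reactants: 1 cyclohexane-1,3-dione
Product: 2 3-oxocyclohex-1-en-1-yl trifluoromethanesulfonate
Conditions: Tf2O, pyridine, CH2Cl2, −78 → 0 °C
Reagents that add atoms: trifluoromethanesulfonic anhydride, O=S(=O)(OS(=O)(=O)C(F)(F)F)C(F)(F)F
Why: O-sulfonylation of the enolized dione gives the vinylogous acyl triflate; standard activation of a cyclic 1,3-dione.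

Step 2
Reactants: 2 3-oxocyclohex-1-en-1-yl trifluoromethanesulfonate
Product: 3 methyl 3-oxocyclohex-1-ene-1-carboxylate
Conditions: Pd(OAc)2 (3 mol%), dppp, CO (1 atm), MeOH, Et3N, DMF, 60 °C
Reagents that add atoms: carbon monoxide, [C-]#[O+]; methanol, CO
Why: Palladium-catalysed alkoxycarbonylation of an enol triflate (oxidative addition to zerovalent palladium, CO insertion, methanolysis); the new carbon is C22.

Step 3
Reactants: 4 2-methylenepropane-1,3-diol
Product: 5 2-[(4-methoxybenzyloxy)methyl]prop-2-en-1-ol
Conditions: NaH (1.0 equiv), 4-MeOC6H4CH2Cl, Bu4NI (cat.), THF, 0 °C → rt (diol in excess)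
Reagents that add atoms: 4-methoxybenzyl chloride, COc1ccc(CCl)cc1
Why: Williamson etherification; monoprotection of a symmetric diol is secured by using the diol in excess.

Step 4
Reactants: 5 2-[(4-methoxybenzyloxy)methyl]prop-2-en-1-ol
Product: 6 1-{[2-(bromomethyl)prop-2-enyloxy]methyl}-4-methoxybenzene
Conditions: CBr4, PPh3, CH2Cl2, 0 °C
Reagents that add atoms: carbon tetrabromide, BrC(Br)(Br)Br
Why: Appel bromination of a primary allylic alcohol; the 2-substituted allyl system is symmetric, so allylic transposition cannot give an isomer.

Step 5
Reactants: 3 methyl 3-oxocyclohex-1-ene-1-carboxylate; 6 1-{[2-(bromomethyl)prop-2-enyloxy]methyl}-4-methoxybenzene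
Product: 8 methyl (1S,2R)-2-{2-[(4-methoxybenzyloxy)methyl]prop-2-enyl}-3-oxocyclohexane-1-carboxylate, via bis-enoxysilane 7 (not isolated)
Conditions: CuCl (5 mol%), NaOtBu (5 mol%), (S)-p-tol-BINAP (5 mol%), Ph2SiH2 (0.55 equiv), PhMe, 0 °C; then 6, Bu4N[Ph3SiF2], CH2Cl2, rt
Reagents that add atoms: none
Why: Tandem asymmetric conjugate reduction and enolate alkylation: the chiral copper hydride (monovalent copper) adds hydride to C12, the β-carbon of the enone, which sets C12; fluoride activation of the regiodefined silyl enol ether 7 then lets the allylic bromide enter at C26 trans to the C12 ester, which fixes C26 as R.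

Step 6
Reactants: 8 methyl (1S,2R)-2-{2-[(4-methoxybenzyloxy)methyl]prop-2-enyl}-3-oxocyclohexane-1-carboxylate
Product: 9 methyl (6R,7S)-6-{2-[(4-methoxybenzyloxy)methyl]prop-2-enyl}-1,4-dioxaspiro[4.5]decane-7-carboxylate
Conditions: HOCH2CH2OH, PPTS (cat.), PhH, reflux (Dean–Stark)
Reagents that add atoms: ethane-1,2-diol, OCCO
Why: Ketalization of C27 removes the more acidic ketone α-hydrogens so that only C12 can be enolized later; the trans arrangement is the thermodynamic one, so acid cannot scramble C26.

Step 7
Reactants: 10 prop-2-yn-1-ol
Product: 11 (Z)-3-iodo-2-methylprop-2-en-1-ol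
Conditions: MeMgBr (2.2 equiv), CuI (10 mol%), THF, −10 °C → rt; then I2, −40 → 0 °C
Reagents that add atoms: methylmagnesium bromide, C[Mg]Br; iodine, II
Why: Copper-catalysed anti-carbomagnesiation of the propargylic alkoxide gives a chelated vinylmagnesium cis to the CH2O group, and iodination proceeds with retention; this fixes the Z geometry that later holds C13 and C17 cis.

Step 8
Reactants: 11 (Z)-3-iodo-2-methylprop-2-en-1-ol
Product: 12 (Z)-3-bromo-1-iodo-2-methylprop-1-ene
Conditions: CBr4, PPh3, CH2Cl2, 0 °C
Reagents that add atoms: carbon tetrabromide, BrC(Br)(Br)Br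
Why: Appel bromination of the primary allylic alcohol under neutral conditions leaves the vinyl iodide geometry untouched.

Step 9
Reactants: 9 methyl (6R,7S)-6-{2-[(4-methoxybenzyloxy)methyl]prop-2-enyl}-1,4-dioxaspiro[4.5]decane-7-carboxylate; 12 (Z)-3-bromo-1-iodo-2-methylprop-1-ene
Product: 13 methyl (6R,7S)-7-[(Z)-3-iodo-2-methylprop-2-enyl]-6-{2-[(4-methoxybenzyloxy)methyl]prop-2-enyl}-1,4-dioxaspiro[4.5]decane-7-carboxylate
Conditions: LiN(iPr)2, THF, −78 °C; then 12, −78 → −20 °C
Reagents that add atoms: none
Why: Ester enolate alkylation creates the quaternary C12; the C26 side chain turns axial to avoid allylic strain with the exocyclic enolate and the bromide attacks the opposite face, so C13 ends trans to C25 and the ester carbon C22 cis to it, the relationship the cage needs.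

Step 10
Reactants: 13 methyl (6R,7S)-7-[(Z)-3-iodo-2-methylprop-2-enyl]-6-{2-[(4-methoxybenzyloxy)methyl]prop-2-enyl}-1,4-dioxaspiro[4.5]decane-7-carboxylate
Product: 14 methyl (6R,7S)-7-[(Z)-5-methoxy-2-methyl-5-oxopent-2-enyl]-6-{2-[(4-methoxybenzyloxy)methyl]prop-2-enyl}-1,4-dioxaspiro[4.5]decane-7-carboxylate
Conditions: BrZnCH2CO2Me (from BrCH2CO2Me and Zn, THF), Pd(PPh3)4 (5 mol%), THF, 60 °C
Reagents that add atoms: methyl bromoacetate (as its zinc enolate), COC(=O)CBr
Why: Negishi-type coupling of a Reformatsky reagent with a vinyl iodide forms C16–C17 with retention of the Z geometry and brings in C17 and C18.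

Step 11
Reactants: 14 methyl (6R,7S)-7-[(Z)-5-methoxy-2-methyl-5-oxopent-2-enyl]-6-{2-[(4-methoxybenzyloxy)methyl]prop-2-enyl}-1,4-dioxaspiro[4.5]decane-7-carboxylate
Product: 15 spiro β-keto ester (enol form; 12S,26R)
Conditions: KOtBu (2.2 equiv), THF, 0 °C → rt; AcOH quench
Reagents that add atoms: none
Why: Dieckmann condensation: the only enolizable ester (C17, also allylic) attacks the C22 ester, the cis alkene preorganizes the six-membered ring D, and deprotonation of the product to a fully conjugated dienolate drives the equilibrium.

Step 12
Reactants: 15 spiro β-keto ester (enol form; 12S,26R)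
Product: 16 spiro dienyl triflate (12S,26R)
Conditions: NaH, PhNTf2, THF, 0 °C → rt
Reagents that add atoms: N-phenylbis(trifluoromethanesulfonimide), O=S(=O)(N(c1ccccc1)S(=O)(=O)C(F)(F)F)C(F)(F)F
Why: O-triflation of the β-keto ester enolate; enolization is possible only toward C17 because C12 is quaternary, so the C17=C22 position of the triflate is unambiguous.

Step 13
Reactants: 16 spiro dienyl triflate (12S,26R)
Product: 17 spiro dienoate 4-methoxybenzyl ether (12S,26R)
Conditions: MeMgBr (1.3 equiv), Fe(acac)3 (5 mol%), THF/NMP, −30 °C
Reagents that add atoms: methylmagnesium bromide, C[Mg]Br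
Why: Iron-catalysed cross-coupling of an alkenyl triflate with a Grignard reagent installs C21 on C22 faster than the esters can be attacked and completes the diene C14=C16–C17=C22.

Step 14
Reactants: 17 spiro dienoate 4-methoxybenzyl ether (12S,26R)
Product: 18 spiro dienoate allylic alcohol (12S,26R)
Conditions: DDQ, CH2Cl2/pH 7 buffer, 0 °C
Reagents that add atoms: none
Why: Oxidative cleavage of the 4-methoxybenzyl ether; the electron-poor, hindered dienoate and the ketal are not affected at 0 °C.

Step 15
Reactants: 18 spiro dienoate allylic alcohol (12S,26R)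
Product: 19 spiro dienoate α-methylene aldehyde (12S,26R)
Conditions: Dess–Martin periodinane, NaHCO3, CH2Cl2, 0 °C → rt
Reagents that add atoms: none
Why: Mild oxidation of the primary allylic alcohol to the 2-substituted acrolein; it is used at once because such enals dimerize on standing.

Step 16
Reactants: 19 spiro dienoate α-methylene aldehyde (12S,26R)
Product: 20 spiro dienoate (E)-triethylsilyl enol ether (12S,26R)
Conditions: (Ph3P)3RhCl (2 mol%), Et3SiH, PhH, 50 °C
Reagents that add atoms: triethylsilane, CC[SiH](CC)CC
Why: Rhodium-catalysed 1,4-hydrosilylation of an enal through its s-cis conformer puts silicon on oxygen and hydrogen on C24, so the oxygen ends cis to the new methyl group and trans to C25, i.e. the E enol ether; the isolated dienoate is not a substrate.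

Step 17
Reactants: 20 spiro dienoate (E)-triethylsilyl enol ether (12S,26R)
Product: 22 tetracyclic hydroxy enoate ketal (C30 hydroxyl syn to C16=C17), via silyl ether 21 (not isolated)
Conditions: PhMe (0.01 M), BHT, Et3N (trace), 170 °C, sealed tube; then Bu4NF, THF, rt
Reagents that add atoms: none
Why: Intramolecular inverse-electron-demand Diels–Alder reaction: the nucleophilic enol ether carbon C23 bonds to C22, the β-carbon of the dienoate, and C30 bonds to C14; the two-atom tether allows only the diene face that carries C26 and only the fused mode (ring C), which sets C14, C22 and C23, and the E geometry places the silyloxy group over the C16=C17 bridge before fluoride frees the alcohol.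

Step 18
Reactants: 22 tetracyclic hydroxy enoate ketal (C30 hydroxyl syn to C16=C17)
Product: 23 tetracyclic hydroxy ester ketal (C17 set)
Conditions: [Ir(cod)(PCy3)(py)]PF6 (5 mol%), H2 (1 atm), CH2Cl2, rt
Reagents that add atoms: none
Why: Hydroxyl-directed homogeneous hydrogenation: iridium bound to the C30 hydroxyl delivers H2 to the face of C16=C17 that looks at the C23–C30 bridge, so H17 lies on that side and C18 points to the C12–C13 bridge; this is also the less hindered face, next to the one-substituent carbinol carbon.

Step 19
Reactants: 23 tetracyclic hydroxy ester ketal (C17 set)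
Product: 25 tetracyclic diketo methyl ester, via keto ketal 24 (not isolated)
Conditions: CrO3, H2SO4, H2O, acetone, 0 °C → rt
Reagents that add atoms: water, O
Why: Chromic acid oxidation of the hindered C30 alcohol with hydrolysis of the dioxolane by the aqueous acid in the same pot; C30 has no α-hydrogen, the ester is not enolized in acid, and C26 can only settle in the cis ring fusion it already has (in the other epimer C27 would eclipse C13).

Step 20
Reactants: 25 tetracyclic diketo methyl ester
Product: 26 C22-methyl isotwistane diketo acid
Conditions: LiI, EtOAc, reflux; then 1 M HCl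
Reagents that add atoms: none
Why: Nucleophilic demethylation by iodide (SN2 at the methyl group) is insensitive to the hindrance at the acyl carbon and is not basic, so C17 is not epimerized.

Step 21
Reactants: 26 C22-methyl isotwistane diketo acid
Product: 27 pentacyclic diketo lactone
Conditions: Pd(OAc)2 (10 mol%), N-acetyl-β-alanine (20 mol%), NaOAc, tBuOOH (70% aq.), (CF3)2CHOH, 60 °C
Reagents that add atoms: none
Why: The carboxylate of 26 binds divalent palladium carrying the mono-N-protected amino acid, and concerted metalation–deprotonation of a C21–H bond gives a six-membered palladacycle (Pd–O–C18–C17–C22–C21); tBuOOH oxidizes it to tetravalent palladium and C(sp3)–O reductive elimination forms O20–C21. The closest known reaction type is the palladium-catalysed, carboxylate-directed C(sp3)–H lactonization of free aliphatic acids with peroxide oxidants, including γ-methyl activation next to a quaternary β-carbon. Ring E closes in a 5-exo-tet sense, the carboxylate oxygen attacking the palladium-bound C21. No stereocentre is formed, and C17, set in step 18, is not touched because no enolizing base is present. The step needs site selectivity only: C21 is the sole γ-carbon with hydrogen (C12, C23 and C14 are quaternary), the methyl groups C15 and C24 are δ and out of reach, and the only β-hydrogens sit on the C16 methylene of the rigid bicycle, where a secondary C–H bond and a strained β-lactone are both unfavourable. The C18–C17–C22–C21 dihedral angle is locked near 60°, which preorganizes the palladacycle. The non-enolizable C30 ketone and the C27 ketone are spectators under these weakly acidic, oxidative conditions.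

Step 22
Reactants: 27 pentacyclic diketo lactone
Product: 29 C9-(2-methoxycarbonylethyl) diketo lactone, via enamine 28 (not isolated)
Conditions: pyrrolidine, TsOH (cat.), PhH, reflux (Dean–Stark); then methyl acrylate, MeCN, reflux; then AcOH/NaOAc/H2O
Reagents that add atoms: methyl acrylate, C=CC(=O)OC
Why: Stork enamine Michael addition: only the C27 ketone can form an enamine (C30 has no α-hydrogen), it forms toward the methylene C9, and monoalkylation brings in C8, C7 and C5; the C9 configuration (chain equatorial expected) is erased in step 23.

Step 23
Reactants: 29 C9-(2-methoxycarbonylethyl) diketo lactone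
Product: 32 7,8-dihydro spirolactone C27 ketone, via silyl enol ether 30 (not isolated), via hydroxy ester 31 (not isolated)
Conditions: TMSOTf, Et3N, CH2Cl2, 0 °C → rt; then acetone, TiCl4, CH2Cl2, −78 → −40 °C; then PPTS (cat.), PhH, 50 °C
Reagents that add atoms: acetone, CC(C)=O
Why: Thermodynamic enol silane (C9=C27; enolization toward the ring-fusion carbon C26 would strain ring C), then Mukaiyama aldol addition to TiCl4-activated acetone: the electrophile reaches C9 from the open face of ring B (axial attack; the cage face is capped by C21), so C2 ends trans to C22 and C8 cis to it as in the target, and the tertiary hydroxyl then closes ring A on the ester (6-exo-trig lactonization).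

Step 24
Reactants: 32 7,8-dihydro spirolactone C27 ketone
Product: 33 7,8-dihydro target
Conditions: MeLi, CeCl3, THF, −78 °C
Reagents that add atoms: methyllithium, [Li]C
Why: Organocerium 1,2-addition to the C27 ketone from the open face (the cage face is blocked by C21) places C28 on the open face and O29 on the cage face; at −78 °C the reagent adds to ketones much faster than to esters, the δ-lactone is a tert-alkyl ester, the γ-lactone is neopentylic, and the C30 ketone sits between two quaternary carbons.

Step 25
Reactants: 33 7,8-dihydro target
Product: 36 CNP0222978.4, via selenide 34 (not isolated), via selenoxide 35 (not isolated)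
Conditions: LiN(iPr)2 (2.5 equiv), THF, −78 °C; PhSeBr; then H2O2 (30% aq.), pyridine, CH2Cl2, 0 °C → rt
Reagents that add atoms: none
Why: Selenoxide syn-elimination: the base forms the C27 alkoxide and then the δ-lactone enolate at the unhindered C7 methylene (the γ-lactone α-hydrogen at C17 is tertiary and shielded), PhSeBr selenates C7, and oxidation followed by syn-elimination toward C8, the only β-hydrogens, gives the ring-A enoate.

## Compound list

1 | cyclohexane-1,3-dione | O=C1CCCC(=O)C1 | starting material
2 | 3-oxocyclohex-1-en-1-yl trifluoromethanesulfonate | O=C1C=C(OS(=O)(=O)C(F)(F)F)CCC1 | intermediate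
3 | methyl 3-oxocyclohex-1-ene-1-carboxylate | COC(=O)C1=CC(=O)CCC1 | intermediate
4 | 2-methylenepropane-1,3-diol | OCC(=C)CO | starting material
5 | 2-[(4-methoxybenzyloxy)methyl]prop-2-en-1-ol | OCC(=C)COCc1ccc(OC)cc1 | intermediate
6 | 1-{[2-(bromomethyl)prop-2-enyloxy]methyl}-4-methoxybenzene | BrCC(=C)COCc1ccc(OC)cc1 | intermediate
7 | bis[(3S)-3-(methoxycarbonyl)cyclohex-1-en-1-yloxy]diphenylsilane | C1(O[Si](c3ccccc3)(c3ccccc3)OC2=C[C@@H](C(=O)OC)CCC2)=C[C@@H](C(=O)OC)CCC1 | intermediate (not isolated)
8 | methyl (1S,2R)-2-{2-[(4-methoxybenzyloxy)methyl]prop-2-enyl}-3-oxocyclohexane-1-carboxylate | O=C1[C@H](CC(=C)COCc2ccc(OC)cc2)[C@@H](C(=O)OC)CCC1 | intermediate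
9 | methyl (6R,7S)-6-{2-[(4-methoxybenzyloxy)methyl]prop-2-enyl}-1,4-dioxaspiro[4.5]decane-7-carboxylate | O1CCOC12[C@H](CC(=C)COCc3ccc(OC)cc3)[C@@H](C(=O)OC)CCC2 | intermediate
10 | prop-2-yn-1-ol | C#CCO | starting material
11 | (Z)-3-iodo-2-methylprop-2-en-1-ol | OC/C(C)=C\I | intermediate
12 | (Z)-3-bromo-1-iodo-2-methylprop-1-ene | BrC/C(C)=C\I | intermediate
13 | methyl (6R,7S)-7-[(Z)-3-iodo-2-methylprop-2-enyl]-6-{2-[(4-methoxybenzyloxy)methyl]prop-2-enyl}-1,4-dioxaspiro[4.5]decane-7-carboxylate | O1CCOC12[C@H](CC(=C)COCc3ccc(OC)cc3)[C@@](C(=O)OC)(C/C(C)=C\I)CCC2 | intermediate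
14 | methyl (6R,7S)-7-[(Z)-5-methoxy-2-methyl-5-oxopent-2-enyl]-6-{2-[(4-methoxybenzyloxy)methyl]prop-2-enyl}-1,4-dioxaspiro[4.5]decane-7-carboxylate | O1CCOC12[C@H](CC(=C)COCc3ccc(OC)cc3)[C@@](C(=O)OC)(C/C(C)=C\CC(=O)OC)CCC2 | intermediate
15 | spiro β-keto ester, enol form (12S,26R): ring B with C27 ethylene ketal and the C26 side chain of 9, spiro at C12 to ring D = C13H2–C14(Me)=C16H–C17(CO2Me)=C22(OH) | O1CCOC12[C@H](CC(=C)COCc3ccc(OC)cc3)[C@]4(CCC2)CC(C)=CC(C(=O)OC)=C4O | intermediate
16 | spiro dienyl triflate (12S,26R): as 15 with OSO2CF3 on C22 | O1CCOC12[C@H](CC(=C)COCc3ccc(OC)cc3)[C@]4(CCC2)CC(C)=CC(C(=O)OC)=C4OS(=O)(=O)C(F)(F)F | intermediate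
17 | spiro dienoate 4-methoxybenzyl ether (12S,26R): as 15 with methyl C21 on C22 | O1CCOC12[C@H](CC(=C)COCc3ccc(OC)cc3)[C@]4(CCC2)CC(C)=CC(C(=O)OC)=C4C | intermediate
18 | spiro dienoate allylic alcohol (12S,26R): side chain CH2–C(=CH2)–CH2OH on C26 | O1CCOC12[C@H](CC(=C)CO)[C@]4(CCC2)CC(C)=CC(C(=O)OC)=C4C | intermediate
19 | spiro dienoate α-methylene aldehyde (12S,26R): side chain CH2–C(=CH2)–CHO on C26 | O1CCOC12[C@H](CC(=C)C=O)[C@]4(CCC2)CC(C)=CC(C(=O)OC)=C4C | intermediate
20 | spiro dienoate (E)-triethylsilyl enol ether (12S,26R): side chain C25H2–C23(Me)=C30H–OSiEt3, oxygen trans to C25 | O1CCOC12[C@H](C/C(C)=C/O[Si](CC)(CC)CC)[C@]4(CCC2)CC(C)=CC(C(=O)OC)=C4C | intermediate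
21 | tetracyclic C30 triethylsilyl ether: isotwistane with C27 ketal, C16=C17 enoate, silyloxy group on C30 syn to the C16=C17 bridge | C2CC[C@@]13C[C@@]4(C)C=C(C(=O)OC)[C@]1(C)[C@@](C)(C[C@H]3C25OCCO5)[C@@H]4O[Si](CC)(CC)CC | intermediate (not isolated)
22 | tetracyclic hydroxy enoate ketal: as 21 with free C30 hydroxyl | C2CC[C@@]13C[C@@]4(C)C=C(C(=O)OC)[C@]1(C)[C@@](C)(C[C@H]3C25OCCO5)[C@@H]4O | intermediate
23 | tetracyclic hydroxy ester ketal: C16–C17 saturated, H17 toward the C23–C30 bridge | C2CC[C@@]13C[C@@]4(C)C[C@@H](C(=O)OC)[C@]1(C)[C@@](C)(C[C@H]3C25OCCO5)[C@@H]4O | intermediate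
24 | tetracyclic C30 keto ester C27 ketal | C2CC[C@@]13C[C@@]4(C)C[C@@H](C(=O)OC)[C@]1(C)[C@@](C)(C[C@H]3C25OCCO5)C4=O | intermediate (not isolated)
25 | tetracyclic diketo methyl ester | C2CC[C@@]13C[C@@]4(C)C[C@@H](C(=O)OC)[C@]1(C)[C@@](C)(C[C@H]3C2=O)C4=O | intermediate
26 | C22-methyl isotwistane diketo carboxylic acid | C2CC[C@@]13C[C@@]4(C)C[C@@H](C(=O)O)[C@]1(C)[C@@](C)(C[C@H]3C2=O)C4=O | intermediate
27 | pentacyclic diketo lactone (ring E closed) | C2CC[C@@]13C[C@@]4(C)C[C@H]5C(=O)OC[C@]51[C@@](C)(C[C@H]3C2=O)C4=O | intermediate
28 | pyrrolidine enamine of 27 (C27=C9) | N1(CCCC1)C2=CCC[C@@]34C[C@@]5(C)C[C@H]6C(=O)OC[C@]63[C@@](C)(C[C@H]42)C5=O | intermediate (not isolated)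
29 | C9-(2-methoxycarbonylethyl) diketo lactone (chain on the cage face of C9) | COC(=O)CC[C@H]2CC[C@@]13C[C@@]4(C)C[C@H]5C(=O)OC[C@]51[C@@](C)(C[C@H]3C2=O)C4=O | intermediate
30 | C27 trimethylsilyl enol ether of 29 (C9=C27) | COC(=O)CCC=2CC[C@@]13C[C@@]4(C)C[C@H]5C(=O)OC[C@]51[C@@](C)(C[C@H]3C2O[Si](C)(C)C)C4=O | intermediate (not isolated)
31 | C9 aldol hydroxy ester (C2 on the open face, C8 on the cage face) | COC(=O)CC[C@@]2(C(C)(C)O)CC[C@@]13C[C@@]4(C)C[C@H]5C(=O)OC[C@]51[C@@](C)(C[C@H]3C2=O)C4=O | intermediate (not isolated)
32 | 7,8-dihydro spirolactone C27 ketone | CC1(C)OC(=O)CC[C@]12CC[C@@]13C[C@@]4(C)C[C@H]5C(=O)OC[C@]51[C@@](C)(C[C@H]3C2=O)C4=O | intermediate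
33 | 7,8-dihydro target (C27 methyl carbinol) | CC1(C)OC(=O)CC[C@]12CC[C@@]13C[C@@]4(C)C[C@H]5C(=O)OC[C@]51[C@@](C)(C[C@H]3[C@@]2(C)O)C4=O | intermediate
34 | C7 phenylselanyl lactone (C7 epimers) | CC1(C)OC(=O)C([Se]c6ccccc6)C[C@]12CC[C@@]13C[C@@]4(C)C[C@H]5C(=O)OC[C@]51[C@@](C)(C[C@H]3[C@@]2(C)O)C4=O | intermediate (not isolated)
35 | C7 phenylseleninyl lactone (selenoxide) | CC1(C)OC(=O)C([Se](=O)c6ccccc6)C[C@]12CC[C@@]13C[C@@]4(C)C[C@H]5C(=O)OC[C@]51[C@@](C)(C[C@H]3[C@@]2(C)O)C4=O | intermediate (not isolated)
36 | CNP0222978.4 | CC1(C)OC(=O)C=C[C@]12CC[C@@]13C[C@@]4(C)C[C@H]5C(=O)OC[C@]51[C@@](C)(C[C@H]3[C@@]2(C)O)C4=O | target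

## Step count and the least certain steps

Total step count: 25. Longest linear sequence: 21 steps (steps 1, 2, 5, 6 and 9 to 25); the two reagent branches (steps 3–4 and 7–8) have two steps each.

Step 21 (key step). Most likely to go wrong: metalation stalls at the neopentylic methyl group, or it goes to the C16 methylene and ends in dehydrogenation of C16–C17; the peroxide may also oxidize next to the C27 ketone. Fallback, from 26 back to 27: the acid is converted (oxalyl chloride, then ammonia) into the primary amide F1. Irradiation with PhI(OAc)2 and I2 generates the amidyl radical, which abstracts hydrogen from C21 by a 1,5-shift (C21 is the only carbon with hydrogen at that distance). Iodination of C21 and closure through the amide oxygen give the iminolactone F2, which buffered aqueous acetic acid hydrolyses to 27. This is a Hofmann–Löffler–Freytag-type remote functionalization under hypoiodite conditions.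

Step 17. Most likely to go wrong: at the temperature needed to join two fully substituted carbons, a 1,5-hydrogen shift moves the ring-D diene out of position, or the enol ether is lost before it adds. Fallback, from 20 back to 24: Me2AlCl at −78 °C turns the cycloaddition into two ionic steps. A Mukaiyama–Michael addition of C23 to C22 gives the aldehyde silyl ketene acetal F3, and a vinylogous Mukaiyama aldol addition of C14 to the C30 aldehyde closes the bicycle. After Bu4NF this gives 22 together with its C30 epimer F4. Both are oxidized (Dess–Martin periodinane) to the keto enoate ketal F5, and hydrogenation over Pd/C from the face of the flat ketone bridge gives 24.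

Step 23. Most likely to go wrong: enolization toward C26 instead of C9, or failure of the bond between two fully substituted carbons (reversal of the aldol addition, or loss of the tertiary hydroxyl group before ring A closes). Fallback, from 27 to 36, with the same face logic but a vinyl group as the C8 unit: aldol condensation with acetaldehyde (LiN(iPr)2; CH3CHO; MsCl, Et3N; DBU) gives the (E)-ethylidene enone F6. γ-Deprotonation with KN(SiMe3)2 gives the extended dienolate, which adds at C9 to acetone (CeCl3) from the open face; the aldolate is trapped in the flask with acryloyl chloride to give the vinyl acrylate F7. Ring-closing metathesis with the second-generation Hoveyda–Grubbs catalyst forms C7=C8 and the unsaturated keto lactone F8, and MeLi/CeCl3 at −78 °C then gives 36 directly.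

Step 5. Most likely to go wrong: poor enantioselectivity because the β-substituent is an ester and not an alkyl group, hydride transfer to the carbon β to the ester, or erosion of the trans relationship by enolate equilibration. Fallback, from 3 back to 8: conjugate reduction with LiBH(sBu)3 and alkylation of the enolate with 6 give the racemic trans keto ester F9. Ketalization with (2R,3R)-butane-2,3-diol gives two diastereomeric ketals that are separated by chromatography, and hydrolysis of the wanted ketal F10 (aq. HCl, THF) returns enantiopure 8.

Step 24. Most likely to go wrong: addition of the methyl reagent to a lactone carbonyl, or enolization instead of addition at the very hindered C27 ketone. Fallback, from 27 back to 33, in which the methyl group is added before ring A exists: the enamine Michael addition of step 22 is run with tert-butyl acrylate to give the tert-butyl keto ester F11. Enol silane formation and the TiCl4–acetone aldol addition give the hydroxy keto tert-butyl ester F12, which does not lactonize. MeLi/CeCl3 then meets only the ketone and an unreactive tert-butyl ester and gives the diol tert-butyl ester F13, and CF3CO2H removes the tert-butyl group and closes ring A to 33.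

## Further compounds

F1 | step 21 | primary amide of acid 26 | C2CC[C@@]13C[C@@]4(C)C[C@@H](C(N)=O)[C@]1(C)[C@@](C)(C[C@H]3C2=O)C4=O
F2 | step 21 | iminolactone (cyclic imidate of ring E) | C2CC[C@@]13C[C@@]4(C)C[C@H]5C(=N)OC[C@]51[C@@](C)(C[C@H]3C2=O)C4=O
F3 | step 17 | Michael adduct: C22–C23 bond formed, C30 aldehyde, silyl ketene acetal at C17 | C2CC[C@@]13CC(C)=CC(=C(OC)O[Si](CC)(CC)CC)[C@]1(C)[C@@](C)(C[C@H]3C25OCCO5)C=O
F4 | step 17 | C30 epimer of 22 | C2CC[C@@]13C[C@@]4(C)C=C(C(=O)OC)[C@]1(C)[C@@](C)(C[C@H]3C25OCCO5)[C@H]4O
F5 | step 17 | tetracyclic C30 keto enoate C27 ketal | C2CC[C@@]13C[C@@]4(C)C=C(C(=O)OC)[C@]1(C)[C@@](C)(C[C@H]3C25OCCO5)C4=O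
F6 | step 23 | (E)-C9-ethylidene diketo lactone | C/C=C2\CC[C@@]13C[C@@]4(C)C[C@H]5C(=O)OC[C@]51[C@@](C)(C[C@H]3C2=O)C4=O
F7 | step 23 | C9 vinyl, C9 2-(acryloyloxy)propan-2-yl diketo lactone | C=C[C@@]2(C(C)(C)OC(=O)C=C)CC[C@@]13C[C@@]4(C)C[C@H]5C(=O)OC[C@]51[C@@](C)(C[C@H]3C2=O)C4=O
F8 | step 23 | unsaturated spirolactone C27 ketone | CC1(C)OC(=O)C=C[C@]12CC[C@@]13C[C@@]4(C)C[C@H]5C(=O)OC[C@]51[C@@](C)(C[C@H]3C2=O)C4=O
F9 | step 5 | racemic trans keto ester (racemate of 8, one enantiomer drawn) | O=C1[C@H](CC(=C)COCc2ccc(OC)cc2)[C@@H](C(=O)OC)CCC1
F10 | step 5 | (2R,3R)-butane-2,3-diol ketal of 8 | C[C@H]1OC2(O[C@@H]1C)[C@H](CC(=C)COCc3ccc(OC)cc3)[C@@H](C(=O)OC)CCC2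
F11 | step 24 | C9-(2-tert-butoxycarbonylethyl) diketo lactone | CC(C)(C)OC(=O)CC[C@H]2CC[C@@]13C[C@@]4(C)C[C@H]5C(=O)OC[C@]51[C@@](C)(C[C@H]3C2=O)C4=O
F12 | step 24 | C9 aldol hydroxy keto tert-butyl ester | CC(C)(C)OC(=O)CC[C@@]2(C(C)(C)O)CC[C@@]13C[C@@]4(C)C[C@H]5C(=O)OC[C@]51[C@@](C)(C[C@H]3C2=O)C4=O
F13 | step 24 | C2,C27 diol tert-butyl ester | CC(C)(C)OC(=O)CC[C@@]2(C(C)(C)O)CC[C@@]13C[C@@]4(C)C[C@H]5C(=O)OC[C@]51[C@@](C)(C[C@H]3[C@@]2(C)O)C4=O
A1 | alternative 1 | spiro cyclohexadiene butenolide with C27 ketal and acetal side chain | C2CC[C@]3(CC(C)=CC4=C3COC4=O)[C@@H](C[C@@H](C)C(OC)OC)C25OCCO5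
A2 | alternative 2 | crotyl bicyclo[2.2.2]octenone γ-lactone | CC(C)(C)[Si](C)(C)OCCCC1=C[C@@]2(C)C[C@H]3C(=O)OC[C@]31[C@@](C)(C/C=C/C)C2=O
A3 | alternative 3 | tricyclic cyclopentanone with cis-fused γ-lactone | C2CC[C@@]13C=C(C)C[C@H]5C(=O)OC[C@]51C(=O)C[C@H]3C24OCCO4
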